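**Strategy.** The target is acylated with 4-hydroxybenzoic acid on O3 of its lower catechin unit. The plan builds ring C of the upper epicatechin unit by an oxa-[4+2] cycloaddition. It exploits the fact that phenol oxygen O1 on ring A sits, through C8a and C4a, ortho to benzylic C4: this array is unmasked as an α-methoxy ortho-quinone methide from a salicylaldehyde acetal, and a (Z)-enol acetate supplies C2=C3. One operation forms C3–C4 and O1–C2, sets the cis C2/C3 stereocentres under chiral acid control and leaves C4 as a methyl ether. Ionisation of that ether then joins C4 to C8 of the benzylated catechin ester, and hydrogenolysis frees the target.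

Key step: step 6

Remark on numbering: flavan numbering is used (O1, C2, C3, C4, C4a, C5 to C8, C8a; ring A is the benzo ring, ring B the C2 aryl, ring C the pyran). "Upper" is the epicatechin unit, "lower" the catechin unit that carries the ester.

Assumption: the sense of induction of the chiral acid in step 6 is not predicted here; the catalyst enantiomer that gives the (2R,3R) series is to be chosen by a test reaction. Compounds 12 and 13 are expected as C4 epimers and are used as such, because step 8 erases C4; their SMILES leave C4 undefined.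

**Step 1**
Reactants: 1 (+)-catechin
Product: 2 5,7,3',4'-tetra-O-benzyl-(+)-catechin
Conditions: BnBr (4.2 equiv), K2CO3, DMF, 0 °C to rt
Reagents that add atoms: benzyl bromide, BrCc1ccccc1
Why: Williamson O-benzylation of the four phenols, which carbonate deprotonates in preference to the C3 alcohol; no stereocentre is touched.

**Step 2**
Reactants: 2 5,7,3',4'-tetra-O-benzyl-(+)-catechin; 3 4-(benzyloxy)benzoic acid
Product: 4 5,7,3',4'-tetra-O-benzyl-(+)-catechin 3-O-[4-(benzyloxy)benzoate]
Conditions: DCC, DMAP (cat.), CH2Cl2, rt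
Reagents that add atoms: none
Why: Steglich esterification of the only free hydroxyl group; acylation at oxygen leaves C3 (S) unchanged.

**Step 3**
Reactants: 5 2,4,6-trihydroxybenzaldehyde
Product: 6 4,6-bis(benzyloxy)-2-hydroxybenzaldehyde
Conditions: BnBr (2.1 equiv), K2CO3, DMF, rt
Reagents that add atoms: benzyl bromide, BrCc1ccccc1
Why: Williamson etherification should stop at the dibenzyl ether, because the last ortho hydroxyl is held in a hydrogen bond to the formyl group and is the least nucleophilic.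

**Step 4**
Reactants: 7 3,4-bis(benzyloxy)benzaldehyde
Product: 8 1,2-bis(benzyloxy)-4-ethynylbenzene
Conditions: dimethyl (1-diazo-2-oxopropyl)phosphonate, K2CO3, MeOH, rt
Reagents that add atoms: dimethyl (1-diazo-2-oxopropyl)phosphonate (Ohira–Bestmann reagent), CC(=O)C(=[N+]=[N-])P(=O)(OC)OC
Why: Seyferth–Gilbert homologation in the Ohira–Bestmann variant; the diazomethylphosphonate anion made in the flask olefinates the aldehyde and the diazoalkene loses nitrogen with a 1,2-hydrogen shift to the terminal alkyne.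

**Step 5**
Reactants: 8 1,2-bis(benzyloxy)-4-ethynylbenzene
Product: 9 (Z)-2-[3,4-bis(benzyloxy)phenyl]ethenyl acetate
Conditions: AcOH (1.2 equiv), Ru(η3-2-methylallyl)2(dppb) (2 mol %; dppb = 1,4-bis(diphenylphosphino)butane), toluene, 45 °C
Reagents that add atoms: acetic acid, CC(=O)O
Why: ruthenium-catalysed anti-Markovnikov hydro-oxycarbonylation of a terminal alkyne; acetate adds to the α-carbon of a ruthenium vinylidene and protonolysis should release the (Z)-enol ester.

**Step 6**
Reactants: 6 4,6-bis(benzyloxy)-2-hydroxybenzaldehyde; 9 (Z)-2-[3,4-bis(benzyloxy)phenyl]ethenyl acetate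
Product: 12 (2R,3R)-5,7-bis(benzyloxy)-2-[3,4-bis(benzyloxy)phenyl]-4-methoxy-3,4-dihydro-2H-chromen-3-yl acetate, via dimethyl acetal 10 (not isolated), via methoxy ortho-quinone methide 11 (not isolated)
Conditions: HC(OMe)3 (1.5 equiv), chiral BINOL-derived N-triflylphosphoramide with 3,3'-bis(2,4,6-triisopropylphenyl) groups (10 mol %), 5 Å MS, CH2Cl2, −40 °C to rt
Reagents that add atoms: trimethyl orthoformate, COC(OC)OC
Why: Proposed new method: the acid turns 6 into acetal 10 and, by loss of methanol, into the (E)-α-methoxy ortho-quinone methide 11, held in the chiral pocket by a hydrogen bond to its carbonyl oxygen (the future O1); 9 then adds in an inverse-electron-demand oxa-[4+2] cycloaddition in which the C3–C4 bond forms ahead of the O1–C2 bond. The closest known reactions are the three-component chroman synthesis from salicylaldehydes, orthoformate and styrenes, and the chiral-Brønsted-acid-catalysed [4+2] cycloadditions of ortho-quinone methides with styrenes; an enol ester reacting through its oxygen-bearing carbon is the new element. Ring C closes as a suprafacial [4π+2π] cycloaddition between the heterodiene O1=C8a–C4a=C4 and the dienophile C2=C3. C2 and C3 are set together: their cis relationship is copied from the Z geometry of 9, their absolute (2R,3R) sense comes from the chiral acid, and the C4 methoxy centre forms without control and is erased in step 8. The step needs C3, not C2, of 9 to attack C4; the para-benzyloxy group of ring B should make the benzylic cation character at C2 far better stabilised than an α-acyloxy cation at C3, which directs the first bond to C3. It also needs the alkene to keep its geometry, which the fast collapse of the O1–C2 bond inside the hydrogen-bonded ion pair should secure.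

**Step 7**
Reactants: 12 (2R,3R)-5,7-bis(benzyloxy)-2-[3,4-bis(benzyloxy)phenyl]-4-methoxy-3,4-dihydro-2H-chromen-3-yl acetate
Product: 13 (2R,3R)-5,7-bis(benzyloxy)-2-[3,4-bis(benzyloxy)phenyl]-4-methoxy-3,4-dihydro-2H-chromen-3-ol
Conditions: K2CO3 (0.2 equiv), MeOH/THF, 0 °C to rt
Reagents that add atoms: none
Why: base-catalysed transesterification of the secondary acetate with methanol; the benzyl ethers and the C4 methyl ether are inert to carbonate and no stereocentre carries an acidic hydrogen.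

**Step 8**
Reactants: 13 (2R,3R)-5,7-bis(benzyloxy)-2-[3,4-bis(benzyloxy)phenyl]-4-methoxy-3,4-dihydro-2H-chromen-3-ol; 4 5,7,3',4'-tetra-O-benzyl-(+)-catechin 3-O-[4-(benzyloxy)benzoate] (3 equiv, excess recovered)
Product: 15 (2R,3S)-5,7-bis(benzyloxy)-2-[3,4-bis(benzyloxy)phenyl]-8-{(2R,3R,4R)-5,7-bis(benzyloxy)-2-[3,4-bis(benzyloxy)phenyl]-3-hydroxy-3,4-dihydro-2H-chromen-4-yl}-3,4-dihydro-2H-chromen-3-yl 4-(benzyloxy)benzoate, via benzylic cation 14 (not isolated)
Conditions: TMSOTf (0.2 equiv), CH2Cl2, −78 to −40 °C; then Et3N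
Reagents that add atoms: none
Why: Lewis-acid ionisation of the C4 methyl ether gives the cation 14, stabilised by the 5,7-dioxygenated ring A, and Friedel–Crafts attack by C8 of 4 on the face anti to the C2 aryl and the C3 oxygen should set C4 (R, 3,4-trans) from either C4 epimer of 13, as in established flavan-3-ol couplings.

**Step 9**
Reactants: 15 the nona-O-benzyl dimer from step 8
Product: 16 the target
Conditions: H2 (1 atm), Pd(OH)2/C, THF/MeOH/H2O, rt
Reagents that add atoms: none
Why: hydrogenolysis of the nine benzyl ethers under neutral conditions; the aryl ester, the interflavan bond and all stereocentres should be unaffected.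

**Compound list**

1 | (+)-catechin, (2R,3S) | O[C@H]1Cc2c(O)cc(O)cc2O[C@@H]1c1ccc(O)c(O)c1 | starting material
2 | 5,7,3',4'-tetra-O-benzyl-(+)-catechin, (2R,3S) | O[C@H]1Cc2c(OCc3ccccc3)cc(OCc3ccccc3)cc2O[C@@H]1c1ccc(OCc2ccccc2)c(OCc2ccccc2)c1 | intermediate
3 | 4-(benzyloxy)benzoic acid | OC(=O)c1ccc(OCc2ccccc2)cc1 | starting material
4 | 5,7,3',4'-tetra-O-benzyl-(+)-catechin 3-O-[4-(benzyloxy)benzoate], (2R,3S) | O=C(O[C@H]1Cc2c(OCc3ccccc3)cc(OCc3ccccc3)cc2O[C@@H]1c1ccc(OCc2ccccc2)c(OCc2ccccc2)c1)c1ccc(OCc2ccccc2)cc1 | intermediate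
5 | 2,4,6-trihydroxybenzaldehyde | O=Cc1c(O)cc(O)cc1O | starting material
6 | 4,6-bis(benzyloxy)-2-hydroxybenzaldehyde | O=Cc1c(O)cc(OCc2ccccc2)cc1OCc1ccccc1 | intermediate
7 | 3,4-bis(benzyloxy)benzaldehyde | O=Cc1ccc(OCc2ccccc2)c(OCc2ccccc2)c1 | starting material
8 | 1,2-bis(benzyloxy)-4-ethynylbenzene | C#Cc1ccc(OCc2ccccc2)c(OCc2ccccc2)c1 | intermediate
9 | (Z)-2-[3,4-bis(benzyloxy)phenyl]ethenyl acetate | CC(=O)O/C=C\c1ccc(OCc2ccccc2)c(OCc2ccccc2)c1 | intermediate
10 | 3,5-bis(benzyloxy)-2-(dimethoxymethyl)phenol | COC(OC)c1c(O)cc(OCc2ccccc2)cc1OCc1ccccc1 | intermediate (not isolated)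
11 | (6E)-3,5-bis(benzyloxy)-6-(methoxymethylidene)cyclohexa-2,4-dien-1-one | CO/C=C1/C(=O)C=C(OCc2ccccc2)C=C1OCc1ccccc1 | intermediate (not isolated)
12 | (2R,3R)-5,7-bis(benzyloxy)-2-[3,4-bis(benzyloxy)phenyl]-4-methoxy-3,4-dihydro-2H-chromen-3-yl acetate; aryl and acetoxy cis; C4 epimers | COC1c2c(OCc3ccccc3)cc(OCc3ccccc3)cc2O[C@H](c2ccc(OCc3ccccc3)c(OCc3ccccc3)c2)[C@@H]1OC(C)=O | intermediate
13 | (2R,3R)-5,7-bis(benzyloxy)-2-[3,4-bis(benzyloxy)phenyl]-4-methoxy-3,4-dihydro-2H-chromen-3-ol; C4 epimers | COC1c2c(OCc3ccccc3)cc(OCc3ccccc3)cc2O[C@H](c2ccc(OCc3ccccc3)c(OCc3ccccc3)c2)[C@@H]1O | intermediate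
14 | (2R,3R)-5,7-bis(benzyloxy)-2-[3,4-bis(benzyloxy)phenyl]-3-hydroxy-3,4-dihydro-2H-chromen-4-ylium | [CH+]1c2c(OCc3ccccc3)cc(OCc3ccccc3)cc2O[C@H](c2ccc(OCc3ccccc3)c(OCc3ccccc3)c2)[C@@H]1O | intermediate (not isolated)
15 | nona-O-benzyl dimer: upper unit (2R,3R,4R) with free 3-OH, lower unit (2R,3S) carrying the 4-(benzyloxy)benzoate, C4 of the upper unit bonded to C8 of the lower unit | O=C(O[C@H]1Cc2c(OCc3ccccc3)cc(OCc3ccccc3)c([C@H]3c4c(OCc5ccccc5)cc(OCc5ccccc5)cc4O[C@H](c4ccc(OCc5ccccc5)c(OCc5ccccc5)c4)[C@@H]3O)c2O[C@@H]1c1ccc(OCc2ccccc2)c(OCc2ccccc2)c1)c1ccc(OCc2ccccc2)cc1 | intermediate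
16 | (2R,3S)-2-(3,4-dihydroxyphenyl)-8-[(2R,3R,4R)-2-(3,4-dihydroxyphenyl)-3,5,7-trihydroxy-3,4-dihydro-2H-chromen-4-yl]-5,7-dihydroxy-3,4-dihydro-2H-chromen-3-yl 4-hydroxybenzoate | O=C(O[C@H]1Cc2c(O)cc(O)c([C@H]3c4c(O)cc(O)cc4O[C@H](c4ccc(O)c(O)c4)[C@@H]3O)c2O[C@@H]1c1ccc(O)c(O)c1)c1ccc(O)cc1 | target

**Totals.** Total step count: 9. Longest linear sequence: 6 steps (steps 4, 5, 6, 7, 8, 9, from 7 to 16).

**Steps most likely to fail**

1. Step 6 (labelled step).
 - What may go wrong: the first bond may form at the aryl-bearing carbon of 9 (regiochemical leakage towards an isoflavan acetal). A stepwise ionic course may also let the C2–C3 bond rotate before ring closure, eroding the cis relationship and the control of the enantioface.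
 - Fallback (known chemistry, same ring closure through C3–C4 with a dienophile of the established styrene class, C3 oxygen introduced afterwards): it sets out from 7 and 6 and comes back at 13.
 - Compound 7 is methylenated (Ph3PCH3Br, KOtBu, THF; Wittig reaction) to 3,4-bis(benzyloxy)styrene F1.
 - Compounds 6 and F1 with HC(OMe)3 under the same chiral acid should give, by the established ortho-quinone methide/styrene [4+2] cycloaddition, (2S)-5,7-bis(benzyloxy)-2-[3,4-bis(benzyloxy)phenyl]-4-methoxychromane F2.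
 - TsOH in warm toluene removes methanol to give (2S)-5,7-bis(benzyloxy)-2-[3,4-bis(benzyloxy)phenyl]-2H-chromene F3.
 - DMDO in acetone/MeOH epoxidises anti to the C2 aryl, and methanol opens the epoxide at benzylic C4 to the 2,3-trans alcohol (2R,3S)-5,7-bis(benzyloxy)-2-[3,4-bis(benzyloxy)phenyl]-4-methoxychroman-3-ol F4.
 - Dess–Martin periodinane gives (2R)-5,7-bis(benzyloxy)-2-[3,4-bis(benzyloxy)phenyl]-4-methoxychroman-3-one F5.
 - LiBH(s-Bu)3 in THF at −78 °C delivers hydride anti to the C2 aryl and returns the 2,3-cis alcohol 13.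

2. Step 8.
 - What may go wrong: the cation 14 may be captured by ring A of a second molecule of 13, so that chains grow to oligomers instead of the cross-coupled dimer.
 - Fallback (blocking group): it sets out from 13 and comes back at 16.
 - Compound 13 is brominated at C8 (NBS, CH2Cl2, −78 °C) to the 8-bromo derivative of 13 F6, whose ring A is blocked at its most nucleophilic position.
 - F6 and 4 are joined with TMSOTf as in step 8 to give the 8-bromo nona-O-benzyl dimer F7.
 - H2, Pd(OH)2/C with Et3N removes the bromine together with the benzyl groups and gives 16.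

3. Step 5.
 - What may go wrong: the Z enol ester may isomerise to E on the ruthenium hydride, or Markovnikov addition may compete, which would pass the wrong geometry on to C2/C3.
 - Fallback (geometry set by hydroboration, C–O bond made afterwards): it sets out from 8 and comes back at 9.
 - Compound 8 undergoes trans-hydroboration with pinacolborane ([RhCl(cod)]2, P(i-Pr)3, Et3N, cyclohexane) to (Z)-2-{2-[3,4-bis(benzyloxy)phenyl]ethenyl}-4,4,5,5-tetramethyl-1,3,2-dioxaborolane F8.
 - KHF2 in MeOH/H2O converts it into potassium (Z)-{2-[3,4-bis(benzyloxy)phenyl]ethenyl}trifluoroborate F9.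
 - Cu(OAc)2-catalysed oxidative coupling with acetic acid (DMAP, 4 Å MS, O2) forms the C–O bond with retention of geometry and gives 9.

**Further compounds**

F1 | step 6 | 3,4-bis(benzyloxy)styrene | C=Cc1ccc(OCc2ccccc2)c(OCc2ccccc2)c1
F2 | step 6 | (2S)-5,7-bis(benzyloxy)-2-[3,4-bis(benzyloxy)phenyl]-4-methoxychromane, C4 epimers | COC1c2c(OCc3ccccc3)cc(OCc3ccccc3)cc2O[C@H](c2ccc(OCc3ccccc3)c(OCc3ccccc3)c2)C1
F3 | step 6 | (2S)-5,7-bis(benzyloxy)-2-[3,4-bis(benzyloxy)phenyl]-2H-chromene | C1=C[C@@H](c2ccc(OCc3ccccc3)c(OCc3ccccc3)c2)Oc2cc(OCc3ccccc3)cc(OCc3ccccc3)c12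
F4 | step 6 | (2R,3S)-5,7-bis(benzyloxy)-2-[3,4-bis(benzyloxy)phenyl]-4-methoxychroman-3-ol, C4 epimers | COC1c2c(OCc3ccccc3)cc(OCc3ccccc3)cc2O[C@H](c2ccc(OCc3ccccc3)c(OCc3ccccc3)c2)[C@H]1O
F5 | step 6 | (2R)-5,7-bis(benzyloxy)-2-[3,4-bis(benzyloxy)phenyl]-4-methoxychroman-3-one, C4 epimers | COC1c2c(OCc3ccccc3)cc(OCc3ccccc3)cc2O[C@H](c2ccc(OCc3ccccc3)c(OCc3ccccc3)c2)C1=O
F6 | step 8 | (2R,3R)-5,7-bis(benzyloxy)-2-[3,4-bis(benzyloxy)phenyl]-8-bromo-4-methoxychroman-3-ol, C4 epimers | COC1c2c(OCc3ccccc3)cc(OCc3ccccc3)c(Br)c2O[C@H](c2ccc(OCc3ccccc3)c(OCc3ccccc3)c2)[C@@H]1O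
F7 | step 8 | 8-bromo nona-O-benzyl dimer (15 with bromine at C8 of the upper unit) | O=C(O[C@H]1Cc2c(OCc3ccccc3)cc(OCc3ccccc3)c([C@H]3c4c(OCc5ccccc5)cc(OCc5ccccc5)c(Br)c4O[C@H](c4ccc(OCc5ccccc5)c(OCc5ccccc5)c4)[C@@H]3O)c2O[C@@H]1c1ccc(OCc2ccccc2)c(OCc2ccccc2)c1)c1ccc(OCc2ccccc2)cc1
F8 | step 5 | (Z)-2-{2-[3,4-bis(benzyloxy)phenyl]ethenyl}-4,4,5,5-tetramethyl-1,3,2-dioxaborolane | CC1(C)OB(/C=C\c2ccc(OCc3ccccc3)c(OCc3ccccc3)c2)OC1(C)C
F9 | step 5 | potassium (Z)-{2-[3,4-bis(benzyloxy)phenyl]ethenyl}trifluoroborate | [K+].F[B-](F)(F)/C=C\c1ccc(OCc2ccccc2)c(OCc2ccccc2)c1
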